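**Retrosynthetic overview**

1. The target is a depside. The aryl ester bond between the carboxyl carbon of ring B and O-4 of ring A is cut last, giving 2,4-dimethoxy-6-propylbenzoyl chloride and benzyl 2,4-dihydroxy-6-pentylbenzoate; ring A is bought intact as olivetolic acid.
2. The strategy rests on the 1,3-alternating oxygen pattern of ring B. Its ester carbon with C1, C2 (O) and C3 is an acetoacetate unit, and C4 (O), C5 and C6 with the propyl chain is a 3-oxohexanoyl unit.
3. Ring B is therefore built by a TiCl4-mediated formal [3+3] cyclocondensation of 1-methoxy-1,3-bis(trimethylsilyloxy)buta-1,3-diene with 1,1-dimethoxyhex-1-en-3-one, which forms C3–C4 and C1–C6.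
4. Ring B is the only ring formed (step 4). It is followed by O-methylation, saponification, acid chloride formation, esterification of the 4-OH of ring A, and hydrogenolysis.

Key step: step 4

Remark: olivetolic acid (12) is taken as a purchased starting material. The enol-ether double bonds of 2, 3 and 7 are written without geometry because they form as isomer mixtures and all end up in the aromatic ring; the target has no stereocentre.

**Route**

Step 1
Reactants: 1 methyl acetoacetate
Product: 2 methyl 3-(trimethylsilyloxy)but-2-enoate
Conditions: Me3SiCl, Et3N, hexane, rt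
Reagents that add atoms: chlorotrimethylsilane, C[Si](C)(C)Cl
Why: Soft enolisation and O-silylation of a β-keto ester with Me3SiCl/Et3N (silyl enol ether formation) is driven by precipitation of the ammonium salt and touches only the ketone enol.

Step 2
Reactants: 2 methyl 3-(trimethylsilyloxy)but-2-enoate
Product: 3 1-methoxy-1,3-bis(trimethylsilyloxy)buta-1,3-diene
Conditions: LiN(iPr)2, THF, −78 °C; then Me3SiCl, −78 °C → rt
Reagents that add atoms: chlorotrimethylsilane, C[Si](C)(C)Cl
Why: Kinetic γ-deprotonation of the vinylogous ester and O-silylation of the extended enolate at the ester oxygen (silyl ketene acetal formation) is the standard way to this bis(silyl enol ether), which is used without chromatography.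

Step 3
Reactants: 4 butanoyl chloride; 5 1,1-dimethoxyethene
Product: 6 1,1-dimethoxyhex-1-en-3-one
Conditions: Et3N, Et2O, 0 °C → rt
Reagents that add atoms: none
Why: C-acylation of the strongly nucleophilic ketene O,O-acetal by the acid chloride gives a dialkoxycarbenium ion that the amine deprotonates to the acylketene acetal, provided the acid chloride is added slowly to excess acetal and base under anhydrous conditions.

Step 4
Reactants: 3 1-methoxy-1,3-bis(trimethylsilyloxy)buta-1,3-diene; 6 1,1-dimethoxyhex-1-en-3-one
Product: 8 methyl 2-hydroxy-4-methoxy-6-propylbenzoate, via open-chain vinylogous ester 7 (not isolated)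
Conditions: TiCl4, CH2Cl2, −78 °C → 20 °C; then aq. HCl
Reagents that add atoms: none
Why: TiCl4 binds the ketone oxygen of 6 and makes its dimethoxy-substituted β-carbon a dialkoxycarbenium-like centre; the terminal CH2 of diene 3, its most nucleophilic carbon, adds there in a vinylogous Mukaiyama–Michael addition and methoxide is lost, which forms the ring-B bond C3–C4 and leaves vinylogous ester 7 still carrying a silyl enol ether next to the ester. That enol-ether carbon then attacks the TiCl4-activated propyl ketone in an intramolecular Mukaiyama aldol addition, a favoured 6-(enolendo)-exo-trig closure that forms C1–C6, and loss of the tertiary oxygen as water followed by enolisation aromatises the ring to the hydrogen-bonded salicylate. The closest known reaction type is the TiCl4-mediated formal [3+3] cyclocondensation of 1,3-bis(silyloxy)buta-1,3-dienes with masked 1,3-dielectrophiles such as 3-silyloxy enones and β,β-dialkoxy enones, which gives salicylates. No stereocentre is created. The step needs regioselectivity, the diene terminus having to meet the acetal carbon and not the ketone carbon; this is expected because the ketone is a deactivated push–pull carbonyl while the β-carbon is the stabilised cationic site, and because after the first bond only 1,2-attack on the ketone closes a six-membered ring, whereas the opposite pairing would give the 6-methoxy-4-propyl isomer.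

Step 5
Reactants: 8 methyl 2-hydroxy-4-methoxy-6-propylbenzoate
Product: 9 methyl 2,4-dimethoxy-6-propylbenzoate
Conditions: MeI, K2CO3, DMF, 40 °C
Reagents that add atoms: iodomethane, CI
Why: Williamson ether synthesis on the single, chelated phenol with excess MeI leaves the methyl ester and the existing ether untouched, so the two methoxy groups of ring B need no differentiation.

Step 6
Reactants: 9 methyl 2,4-dimethoxy-6-propylbenzoate
Product: 10 2,4-dimethoxy-6-propylbenzoic acid
Conditions: KOH, DMSO/H2O, 90 °C; then aq. HCl, 0 °C
Reagents that add atoms: potassium hydroxide, [K+].[OH-]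
Why: Saponification of the doubly ortho-substituted ester needs poorly solvated hydroxide at elevated temperature, conditions the aryl methyl ethers tolerate, and cold acidification avoids protodecarboxylation of the electron-rich acid.

Step 7
Reactants: 10 2,4-dimethoxy-6-propylbenzoic acid
Product: 11 2,4-dimethoxy-6-propylbenzoyl chloride
Conditions: (COCl)2, DMF (cat.), CH2Cl2, 0 °C → rt
Reagents that add atoms: oxalyl chloride, O=C(Cl)C(=O)Cl
Why: DMF-catalysed acid chloride formation through the chloroiminium (Vilsmeier-type) intermediate is mild and gives only gaseous co-products, so the crude chloride can be concentrated and used directly.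

Step 8
Reactants: 12 olivetolic acid (2,4-dihydroxy-6-pentylbenzoic acid)
Product: 13 benzyl 2,4-dihydroxy-6-pentylbenzoate
Conditions: BnBr, KHCO3, DMF, rt
Reagents that add atoms: benzyl bromide, BrCc1ccccc1
Why: KHCO3 deprotonates only the carboxylic acid and not the phenols, so SN2 alkylation of the carboxylate with BnBr gives the benzyl ester selectively, and room temperature avoids decarboxylation of the β-resorcylic acid.

Step 9
Reactants: 11 2,4-dimethoxy-6-propylbenzoyl chloride; 13 benzyl 2,4-dihydroxy-6-pentylbenzoate
Product: 14 benzyl 4-[(2,4-dimethoxy-6-propylbenzoyl)oxy]-2-hydroxy-6-pentylbenzoate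
Conditions: Et3N, DMAP (cat.), CH2Cl2, 0 °C → rt
Reagents that add atoms: none
Why: Nucleophilic acyl substitution (base-mediated phenol acylation) with one equivalent of acid chloride should occur at the free and more acidic 4-OH, because the 2-OH is hydrogen-bonded to the ester carbonyl and flanked by it.

Step 10
Reactants: 14 benzyl 4-[(2,4-dimethoxy-6-propylbenzoyl)oxy]-2-hydroxy-6-pentylbenzoate
Product: 15 4-[(2,4-dimethoxy-6-propylbenzoyl)oxy]-2-hydroxy-6-pentylbenzoic acid (target)
Conditions: H2 (1 atm), Pd/C, EtOAc, rt
Reagents that add atoms: none
Why: Catalytic hydrogenolysis cleaves only the benzylic C–O bond of the benzyl ester, while the aryl ester of the depside, the methyl ethers and the arenes are inert under these neutral conditions.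

**Compound list**

1 | methyl acetoacetate | COC(=O)CC(C)=O | starting material
2 | methyl 3-(trimethylsilyloxy)but-2-enoate (E/Z mixture) | COC(=O)C=C(C)O[Si](C)(C)C | intermediate
3 | 1-methoxy-1,3-bis(trimethylsilyloxy)buta-1,3-diene | C=C(O[Si](C)(C)C)C=C(OC)O[Si](C)(C)C | intermediate
4 | butanoyl chloride | CCCC(Cl)=O | starting material
5 | 1,1-dimethoxyethene | C=C(OC)OC | starting material
6 | 1,1-dimethoxyhex-1-en-3-one | CCCC(=O)C=C(OC)OC | intermediate
7 | methyl 5-methoxy-7-oxo-3-(trimethylsilyloxy)deca-2,5-dienoate (isomer mixture, not isolated) | COC(=O)C=C(O[Si](C)(C)C)CC(OC)=CC(=O)CCC | intermediate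
8 | methyl 2-hydroxy-4-methoxy-6-propylbenzoate | CCCc1cc(OC)cc(O)c1C(=O)OC | intermediate
9 | methyl 2,4-dimethoxy-6-propylbenzoate | CCCc1cc(OC)cc(OC)c1C(=O)OC | intermediate
10 | 2,4-dimethoxy-6-propylbenzoic acid | CCCc1cc(OC)cc(OC)c1C(=O)O | intermediate
11 | 2,4-dimethoxy-6-propylbenzoyl chloride | CCCc1cc(OC)cc(OC)c1C(=O)Cl | intermediate
12 | olivetolic acid (2,4-dihydroxy-6-pentylbenzoic acid) | CCCCCc1cc(O)cc(O)c1C(=O)O | starting material
13 | benzyl 2,4-dihydroxy-6-pentylbenzoate | CCCCCc1cc(O)cc(O)c1C(=O)OCc1ccccc1 | intermediate
14 | benzyl 4-[(2,4-dimethoxy-6-propylbenzoyl)oxy]-2-hydroxy-6-pentylbenzoate | CCCCCc1cc(OC(=O)c2c(CCC)cc(OC)cc2OC)cc(O)c1C(=O)OCc1ccccc1 | intermediate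
15 | 4-[(2,4-dimethoxy-6-propylbenzoyl)oxy]-2-hydroxy-6-pentylbenzoic acid | CCCCCc1cc(OC(=O)c2c(CCC)cc(OC)cc2OC)cc(O)c1C(=O)O | target

**Step count**

Total steps: 10. Longest linear sequence: 8 steps (steps 1, 2, 4, 5, 6, 7, 9, 10, from methyl acetoacetate).

**Steps most likely to fail**

Step 4 (ring-forming cyclocondensation). The diene terminus may attack the ketone carbon instead of the acetal carbon, which would lead to the regioisomeric salicylate. The ketene acetal may also be hydrolysed by the Lewis acid before the first C–C bond forms, or the sequence may stall before ring closure and aromatisation. The fallback sets out from methyl acetoacetate 1 and comes back to the route at 9. Michael addition of 1 to commercial methyl (E)-hex-2-enoate (CCC/C=C/C(=O)OC) with NaOMe in refluxing MeOH, followed in the same pot by Dieckmann closure, should give methyl 2-hydroxy-4-oxo-6-propylcyclohex-2-ene-1-carboxylate F1. Bromination and dehydrobromination with Br2 in DMF (0 °C, then 80 °C) should aromatise it to methyl 2,4-dihydroxy-6-propylbenzoate F2. Double O-methylation with excess MeI and K2CO3 in DMF then gives 9.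

Step 3 (acylation of the ketene acetal). Chloride may demethylate the acylated dialkoxycarbenium ion to the β-keto ester, the amine may dehydrochlorinate the acid chloride to ethylketene, or the moisture-sensitive product may hydrolyse during isolation. The fallback sets out from butanoyl chloride 4 and comes back to the route at 6. Friedel–Crafts acylation of 1,1-dichloroethene (C=C(Cl)Cl) with AlCl3 in CH2Cl2 at 0 °C should give 1,1,1-trichlorohexan-3-one F3. This loses HCl on distillation or with Et3N to give 1,1-dichlorohex-1-en-3-one F4. Two successive addition–elimination substitutions with NaOMe (2 equiv) in MeOH at 0 °C then deliver 6.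

Step 9 (depside esterification). Acyl transfer from the doubly ortho-substituted acid chloride may be slow, so that over-acylation at the chelated 2-OH or hydrolysis of the chloride competes with the wanted mono-acylation. The fallback sets out from acid chloride 11 and comes back to the route at 15. Vilsmeier–Haack formylation of commercial olivetol (CCCCCc1cc(O)cc(O)c1; POCl3, DMF, 0 °C → rt, then aqueous hydrolysis) should give 2,4-dihydroxy-6-pentylbenzaldehyde F5, whose 2-OH is even more firmly chelated. Acylation of its 4-OH with 11 (K2CO3, acetone, rt) should give 4-formyl-3-hydroxy-5-pentylphenyl 2,4-dimethoxy-6-propylbenzoate F6. Pinnick oxidation (NaClO2, NaH2PO4, 2-methylbut-2-ene, t-BuOH/H2O, rt) then converts the aldehyde into the carboxylic acid 15, with no benzyl ester and no hydrogenolysis.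

**Further compounds**

F1 | step 4 | methyl 2-hydroxy-4-oxo-6-propylcyclohex-2-ene-1-carboxylate (racemic diastereomer mixture) | CCCC1CC(=O)C=C(O)C1C(=O)OC
F2 | step 4 | methyl 2,4-dihydroxy-6-propylbenzoate | CCCc1cc(O)cc(O)c1C(=O)OC
F3 | step 3 | 1,1,1-trichlorohexan-3-one | CCCC(=O)CC(Cl)(Cl)Cl
F4 | step 3 | 1,1-dichlorohex-1-en-3-one | CCCC(=O)C=C(Cl)Cl
F5 | step 9 | 2,4-dihydroxy-6-pentylbenzaldehyde | CCCCCc1cc(O)cc(O)c1C=O
F6 | step 9 | 4-formyl-3-hydroxy-5-pentylphenyl 2,4-dimethoxy-6-propylbenzoate | CCCCCc1cc(OC(=O)c2c(CCC)cc(OC)cc2OC)cc(O)c1C=O
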